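**Plan**

Labels: ring A is the benzo ring and ring C the pyranone of the flavanone; ring B is the 2-aryl ring and ring D the dimethyldihydropyran fused to it. The B/D unit is numbered as a chromane (O1, C2, C3, C4, C4a, C5 to C8, C8a).

- Cuts: first the flavanone C2–aryl bond (a 7-silyloxy-8-prenylchromone plus an arylboronic acid). In the B/D fragment, next the C6–B and C8–prenyl bonds (back to Br and I), then the C3–C4 saturation, and last the C4–C4a bond of ring D. The ring A prenyl group goes back to a 7-O-(2-methylbut-3-en-2-yl) ether of 7-hydroxychromone.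
- Enabling feature: in ring D, O1 carries the quaternary gem-dimethyl carbon C2, so the ether O1–C2(CH3)2–C3≡C4H of 4-bromo-2-iodophenol holds its terminal alkyne carbon C4 over the one free ortho carbon C4a of ring B. The other ortho carbon, C8, carries iodine, the later prenyl site.
- Forward order: ring D closes first by gold-catalysed 6-endo-dig hydroarylation. C3=C4 is then saturated, iodine is exchanged for prenyl and bromine for boron.
- Separately, 7-hydroxychromone (rings A and C) is prenylated at C8 by an aromatic Claisen rearrangement and silylated. The two fragments are joined by conjugate addition, which turns the chromone into the flavanone, and the silyl group is removed.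
- Stereochemistry: the only stereocentre, flavanone C2 (S), is set in step 10 by the chiral pyridine-oxazoline ligand on divalent palladium (catalyst control) and kept by base-free conditions afterwards.

Key step: step 2

Assumption: the sense of induction of Pd(OCOCF3)2/t-BuPyOx on chromones is taken to follow that on cyclic enones, so the (R)-ligand should give the (2S)-flavanone; if the opposite sense were found, the (S)-ligand would be used with no other change.

**Route**

Step 1
Reactants: 1 4-bromo-2-iodophenol
Product: 2 4-bromo-2-iodo-1-[(2-methylbut-3-yn-2-yl)oxy]benzene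
Conditions: 3-chloro-3-methylbut-1-yne, DBU, CuCl2·2H2O (1 mol%), MeCN, 0 °C to rt
Reagents that add atoms: 3-chloro-3-methylbut-1-yne, C#CC(C)(C)Cl
Why: Copper-catalysed propargylic etherification, in which a copper acetylide of the tertiary chloride ionises to a copper allenylidene that the phenoxide should capture at the tertiary carbon, a pathway that tolerates hindered and electron-poor phenols where direct SN2 alkylation is impossible.

Step 2
Reactants: 2 4-bromo-2-iodo-1-[(2-methylbut-3-yn-2-yl)oxy]benzene
Product: 3 6-bromo-8-iodo-2,2-dimethyl-2H-chromene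
Conditions: [Au{P(t-Bu)2(2-biphenylyl)}(NCMe)]SbF6 (3 mol%), ClCH2CH2Cl, rt to 60 °C
Reagents that add atoms: none
Why: The cationic monovalent gold complex coordinates the terminal alkyne of 2, and the arene attacks the activated triple bond anti to gold through its only unsubstituted ortho carbon (C4a), after which the arenium intermediate rearomatises by proton loss and the vinylgold species is protodeaurated, freeing the catalyst. The closest known reaction type is the gold- or platinum-catalysed intramolecular hydroarylation of aryl propargyl ethers to 2H-chromenes, a Friedel-Crafts-type alkenylation. Ring D closes in the 6-endo-dig mode by forming the C4–C4a bond, attack at the internal alkyne carbon (5-exo-dig) being disfavoured by the electron-withdrawing propargylic oxygen and by the strain of the exocyclic vinylgold it would give. No stereocentre is formed. The step needs regioselectivity between the two ortho carbons, secured by the iodine atom at C8, and chemoselectivity for alkyne activation over ionisation of the tertiary propargylic C–O bond, secured by a soft carbophilic catalyst at mild temperature and helped by the gem-dimethyl group at C2, which favours the reactive rotamer. The aryl C–I and C–Br bonds are inert to monovalent gold.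

Step 3
Reactants: 3 6-bromo-8-iodo-2,2-dimethyl-2H-chromene
Product: 4 6-bromo-8-iodo-2,2-dimethylchromane
Conditions: H2 (3 atm), RhCl(PPh3)3 (5 mol%), benzene/EtOH 1:1, rt
Reagents that add atoms: none
Why: Homogeneous hydrogenation with RhCl(PPh3)3 should saturate the cis-disubstituted styrene-type C3=C4 bond while leaving untouched the aryl C–I and C–Br bonds, which heterogeneous palladium would cleave.

Step 4
Reactants: 4 6-bromo-8-iodo-2,2-dimethylchromane
Product: 6 6-bromo-2,2-dimethyl-8-(3-methylbut-2-en-1-yl)chromane, via arylmagnesium chloride 5 (not isolated)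
Conditions: i-PrMgCl·LiCl, THF, −20 °C; then Li2CuCl4 (3 mol%), prenyl bromide, −20 to 0 °C
Reagents that add atoms: 1-bromo-3-methylbut-2-ene (prenyl bromide), CC(C)=CCBr
Why: Halogen–magnesium exchange is much faster for the aryl iodide (assisted by the ortho ring oxygen) than for the bromide, and Grignard reagent 5 should then undergo copper-catalysed allylic substitution at the primary carbon of prenyl bromide, since attack at the tertiary end would build a quaternary benzylic carbon.

Step 5
Reactants: 6 6-bromo-2,2-dimethyl-8-(3-methylbut-2-en-1-yl)chromane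
Product: 9 [2,2-dimethyl-8-(3-methylbut-2-en-1-yl)chroman-6-yl]boronic acid, via aryllithium 7 (not isolated), via lithium aryl(triisopropoxy)borate 8 (not isolated)
Conditions: n-BuLi, THF, −78 °C; B(Oi-Pr)3, −78 °C to rt; 1 M HCl, 0 °C
Reagents that add atoms: triisopropyl borate, CC(C)OB(OC(C)C)OC(C)C; water, O
Why: Bromine–lithium exchange at −78 °C is faster than deprotonation of the prenyl CH2 group, and trapping of aryllithium 7 with the borate followed by mild acid hydrolysis of ate complex 8 is the standard route to arylboronic acids.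

Step 6
Reactants: 10 7-hydroxy-4H-chromen-4-one
Product: 11 7-[(2-methylbut-3-yn-2-yl)oxy]-4H-chromen-4-one
Conditions: 3-chloro-3-methylbut-1-yne, DBU, CuCl2·2H2O (1 mol%), MeCN, 0 °C to rt
Reagents that add atoms: 3-chloro-3-methylbut-1-yne, C#CC(C)(C)Cl
Why: The same copper-catalysed propargylic etherification as in step 1, well suited to the acidic 7-hydroxyl group (a vinylogous acid), which is a poor SN2 nucleophile but a good partner for the copper allenylidene.

Step 7
Reactants: 11 7-[(2-methylbut-3-yn-2-yl)oxy]-4H-chromen-4-one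
Product: 12 7-[(2-methylbut-3-en-2-yl)oxy]-4H-chromen-4-one
Conditions: H2 (1 atm), Pd/CaCO3 poisoned with Pb(OAc)2, quinoline, EtOAc, rt
Reagents that add atoms: none
Why: Semihydrogenation over lead-poisoned palladium with quinoline should stop at the alkene and should leave the chromone C2=C3 bond, part of a vinylogous ester, untouched.

Step 8
Reactants: 12 7-[(2-methylbut-3-en-2-yl)oxy]-4H-chromen-4-one
Product: 14 7-hydroxy-8-(3-methylbut-2-en-1-yl)-4H-chromen-4-one, via 8H-chromene-4,7-dione 13 (not isolated)
Conditions: N,N-diethylaniline, 130 °C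
Reagents that add atoms: none
Why: Aromatic Claisen rearrangement, in which the [3,3]-sigmatropic shift delivers the allyl unit with inversion to C8, the ortho carbon joined to C7 by the bond of higher double-bond character in the benzopyranone (as with 7-allyloxy-coumarins and -chromones), and dienone 13 then tautomerises to the phenol.

Step 9
Reactants: 14 7-hydroxy-8-(3-methylbut-2-en-1-yl)-4H-chromen-4-one
Product: 15 8-(3-methylbut-2-en-1-yl)-7-[(triisopropylsilyl)oxy]-4H-chromen-4-one
Conditions: TIPSCl, imidazole, DMF, rt
Reagents that add atoms: chlorotriisopropylsilane, CC(C)[Si](Cl)(C(C)C)C(C)C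
Why: Silylation of the acidic phenol gives a bulky silyl ether that should survive the aqueous, weakly acidic conditions of step 10 and can later be removed without acid or strong base.

Step 10
Reactants: 15 8-(3-methylbut-2-en-1-yl)-7-[(triisopropylsilyl)oxy]-4H-chromen-4-one; 9 [2,2-dimethyl-8-(3-methylbut-2-en-1-yl)chroman-6-yl]boronic acid
Product: 16 (2S)-2-[2,2-dimethyl-8-(3-methylbut-2-en-1-yl)chroman-6-yl]-8-(3-methylbut-2-en-1-yl)-7-[(triisopropylsilyl)oxy]chroman-4-one
Conditions: Pd(OCOCF3)2 (5 mol%), (R)-4-tert-butyl-2-(pyridin-2-yl)-4,5-dihydro-1,3-oxazole ((R)-t-BuPyOx, 6 mol%), NH4PF6 (30 mol%), H2O (5 equiv), ClCH2CH2Cl, 60 °C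
Reagents that add atoms: none
Why: Asymmetric conjugate addition of an arylboronic acid to a chromone under divalent palladium catalysis, in which transmetalation gives an arylpalladium species whose enantio-determining migratory insertion into the C2=C3 bond is steered by the tert-butyl group of the (R)-ligand to give the (2S) centre, and the palladium enolate is protonated by water under base-free conditions that do not open ring C.

Step 11
Reactants: 16 (2S)-2-[2,2-dimethyl-8-(3-methylbut-2-en-1-yl)chroman-6-yl]-8-(3-methylbut-2-en-1-yl)-7-[(triisopropylsilyl)oxy]chroman-4-one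
Product: 17 (2S)-2-[2,2-dimethyl-8-(3-methylbut-2-en-1-yl)chroman-6-yl]-7-hydroxy-8-(3-methylbut-2-en-1-yl)chroman-4-one
Conditions: Bu4NF, AcOH, THF, 0 °C
Reagents that add atoms: none
Why: Fluoride cleaves the Si–O bond and acetic acid buffers the phenoxide, so the C2 stereocentre (which would racemise by base-induced retro-oxa-Michael opening of ring C) and the acid-sensitive ortho-prenylphenol unit should both be preserved.

**Compound list**

1 | 4-bromo-2-iodophenol | Oc1ccc(Br)cc1I | starting material
2 | 4-bromo-2-iodo-1-[(2-methylbut-3-yn-2-yl)oxy]benzene | C#CC(C)(C)Oc1ccc(Br)cc1I | intermediate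
3 | 6-bromo-8-iodo-2,2-dimethyl-2H-chromene | CC1(C)C=Cc2cc(Br)cc(I)c2O1 | intermediate
4 | 6-bromo-8-iodo-2,2-dimethylchromane | CC1(C)CCc2cc(Br)cc(I)c2O1 | intermediate
5 | (6-bromo-2,2-dimethylchroman-8-yl)magnesium chloride (LiCl complex) | CC1(C)CCc2cc(Br)cc([Mg]Cl)c2O1 | intermediate (not isolated)
6 | 6-bromo-2,2-dimethyl-8-(3-methylbut-2-en-1-yl)chromane | CC(C)=CCc1cc(Br)cc2c1OC(C)(C)CC2 | intermediate
7 | [2,2-dimethyl-8-(3-methylbut-2-en-1-yl)chroman-6-yl]lithium | CC(C)=CCc1cc([Li])cc2c1OC(C)(C)CC2 | intermediate (not isolated)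
8 | lithium [2,2-dimethyl-8-(3-methylbut-2-en-1-yl)chroman-6-yl]triisopropoxyborate | [Li+].CC(C)O[B-](OC(C)C)(OC(C)C)c1cc(CC=C(C)C)c2OC(C)(C)CCc2c1 | intermediate (not isolated)
9 | [2,2-dimethyl-8-(3-methylbut-2-en-1-yl)chroman-6-yl]boronic acid | CC(C)=CCc1cc(B(O)O)cc2c1OC(C)(C)CC2 | intermediate
10 | 7-hydroxy-4H-chromen-4-one | O=c1ccoc2cc(O)ccc12 | starting material
11 | 7-[(2-methylbut-3-yn-2-yl)oxy]-4H-chromen-4-one | O=c1ccoc2cc(OC(C)(C)C#C)ccc12 | intermediate
12 | 7-[(2-methylbut-3-en-2-yl)oxy]-4H-chromen-4-one | O=c1ccoc2cc(OC(C)(C)C=C)ccc12 | intermediate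
13 | racemic 8-(3-methylbut-2-en-1-yl)-8H-chromene-4,7-dione | O=C1C=CC2=C(OC=CC2=O)C1CC=C(C)C | intermediate (not isolated)
14 | 7-hydroxy-8-(3-methylbut-2-en-1-yl)-4H-chromen-4-one | O=c1ccoc2c(CC=C(C)C)c(O)ccc12 | intermediate
15 | 8-(3-methylbut-2-en-1-yl)-7-[(triisopropylsilyl)oxy]-4H-chromen-4-one | O=c1ccoc2c(CC=C(C)C)c(O[Si](C(C)C)(C(C)C)C(C)C)ccc12 | intermediate
16 | (2S)-2-[2,2-dimethyl-8-(3-methylbut-2-en-1-yl)chroman-6-yl]-8-(3-methylbut-2-en-1-yl)-7-[(triisopropylsilyl)oxy]chroman-4-one | CC(C)=CCc1cc([C@@H]2CC(=O)c3ccc(O[Si](C(C)C)(C(C)C)C(C)C)c(CC=C(C)C)c3O2)cc2c1OC(C)(C)CC2 | intermediate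
17 | (2S)-2-[2,2-dimethyl-8-(3-methylbut-2-en-1-yl)chroman-6-yl]-7-hydroxy-8-(3-methylbut-2-en-1-yl)chroman-4-one | CC(C)=CCc1cc([C@@H]2CC(=O)c3ccc(O)c(CC=C(C)C)c3O2)cc2c1OC(C)(C)CC2 | target

**Step count**

Total: 11 steps. Longest linear sequence: 7 steps (steps 1, 2, 3, 4, 5, 10, 11, from 4-bromo-2-iodophenol).

**Steps most likely to fail**

Step 2. The gold catalyst may ionise the tertiary propargylic C–O bond, which is weakened by the electron-poor dihalophenoxide leaving group, or the halogen-deactivated ring may attack the activated alkyne too slowly. The fallback sets out from 2 and returns at 3 by a purely thermal pericyclic cascade in place of π-acid catalysis. Heating 2 in N,N-diethylaniline at about 180 °C should bring about an aromatic propargyl Claisen rearrangement to the free ortho carbon, giving racemic 4-bromo-2-iodo-6-(3-methylbuta-1,2-dien-1-yl)cyclohexa-2,4-dien-1-one F1. This enolises to 4-bromo-2-iodo-6-(3-methylbuta-1,2-dien-1-yl)phenol F2. A [1,5]-hydrogen shift then gives the ortho-quinone methide (6Z)-4-bromo-2-iodo-6-(3-methylbut-2-en-1-ylidene)cyclohexa-2,4-dien-1-one F3, whose oxa-6π electrocyclisation closes the pyran ring at oxygen and gives 3.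

Step 10. Facial selectivity may be poor on this electron-rich, ortho-substituted chromone, and the electron-rich boronic acid may protodeboronate before it transmetalates. The fallback sets out from 15 and 9 and returns at 16 by giving up catalyst control in the C–C bond formation and resolving afterwards. Conjugate addition with the achiral, more reactive catalyst Pd(OCOCF3)2/2,2'-bipyridine should give racemic 2-[2,2-dimethyl-8-(3-methylbut-2-en-1-yl)chroman-6-yl]-8-(3-methylbut-2-en-1-yl)-7-[(triisopropylsilyl)oxy]chroman-4-one F4. Kinetic resolution by asymmetric transfer hydrogenation with RhCl[(R,R)-TsDPEN](C5Me5) and HCO2H/Et3N should follow. By the usual sense for aryl ketones this catalyst delivers hydride to give the (4R)-alcohol anti to the 2-aryl group, so it should consume the (2R)-ketone faster and convert it into the cis-alcohol (2R,4R)-2-[2,2-dimethyl-8-(3-methylbut-2-en-1-yl)chroman-6-yl]-8-(3-methylbut-2-en-1-yl)-7-[(triisopropylsilyl)oxy]chroman-4-ol F5. Chromatography removes this alcohol and leaves the unreacted (2S)-ketone 16; isolated alkenes are not touched by transfer hydrogenation.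

Step 8. The [3,3] shift may go partly to C6 instead of C8, and at the temperature needed the ortho-prenylphenol may react further. The fallback sets out from 10 and returns at 15 by replacing the sigmatropic prenyl transfer with a cross-coupling at a halogen placed at C8. Iodination of 10 with N-iodosuccinimide in DMF, which for 7-hydroxybenzopyranones goes to C8, should give 7-hydroxy-8-iodo-4H-chromen-4-one F6. Silylation (TIPSCl, imidazole) gives 8-iodo-7-[(triisopropylsilyl)oxy]-4H-chromen-4-one F7. A Suzuki–Miyaura coupling with 4,4,5,5-tetramethyl-2-(3-methylbut-2-en-1-yl)-1,3,2-dioxaborolane then gives 15; it would use Pd(OAc)2, a bulky dialkylbiarylphosphine chosen for coupling at the unsubstituted allyl terminus, and K3PO4 in THF/H2O.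

**Further compounds**

F1 | step 2 | racemic 4-bromo-2-iodo-6-(3-methylbuta-1,2-dien-1-yl)cyclohexa-2,4-dien-1-one | O=C1C(I)=CC(Br)=CC1C=C=C(C)C
F2 | step 2 | 4-bromo-2-iodo-6-(3-methylbuta-1,2-dien-1-yl)phenol | CC(C)=C=Cc1cc(Br)cc(I)c1O
F3 | step 2 | (6Z)-4-bromo-2-iodo-6-(3-methylbut-2-en-1-ylidene)cyclohexa-2,4-dien-1-one | CC(C)=C/C=C1/C=C(Br)C=C(I)C1=O
F4 | step 10 | racemic 2-[2,2-dimethyl-8-(3-methylbut-2-en-1-yl)chroman-6-yl]-8-(3-methylbut-2-en-1-yl)-7-[(triisopropylsilyl)oxy]chroman-4-one | CC(C)=CCc1cc(C2CC(=O)c3ccc(O[Si](C(C)C)(C(C)C)C(C)C)c(CC=C(C)C)c3O2)cc2c1OC(C)(C)CC2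
F5 | step 10 | (2R,4R)-2-[2,2-dimethyl-8-(3-methylbut-2-en-1-yl)chroman-6-yl]-8-(3-methylbut-2-en-1-yl)-7-[(triisopropylsilyl)oxy]chroman-4-ol | CC(C)=CCc1cc([C@H]2C[C@@H](O)c3ccc(O[Si](C(C)C)(C(C)C)C(C)C)c(CC=C(C)C)c3O2)cc2c1OC(C)(C)CC2
F6 | step 8 | 7-hydroxy-8-iodo-4H-chromen-4-one | O=c1ccoc2c(I)c(O)ccc12
F7 | step 8 | 8-iodo-7-[(triisopropylsilyl)oxy]-4H-chromen-4-one | O=c1ccoc2c(I)c(O[Si](C(C)C)(C(C)C)C(C)C)ccc12
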